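## The problem

The target 30 is a ten-membered carbocycle (C1–C10, germacrane numbering) fused at C6–C7 to a butenolide whose alkene is the tetrasubstituted C7=C11 bond. It also carries a trans oxirane on C4–C5 and a ring-cis C1=C10 enal (CIP E, formyl carbon C14 outside the ring).

There are four stereocentres: C4 and C5 of the epoxide (R,R), the lactone carbinol C6 (R) and the acyloxy carbon C8 (S). The C6–O and C8–O bonds lie on opposite faces of the ring.

C8 is insulated from the other centres by the planar C7, so it is the only centre that can be set alone, at the start, by a catalytic asymmetric reaction. C6 and the epoxide must then be related to it across a flexible medium ring, where acyclic models do not apply.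

The ring is the second difficulty: it holds five sp2 ring carbons and must be closed against strain without scrambling either trisubstituted alkene.

Little in the molecule tolerates rough treatment. The epoxide is opened by acid, the enal is attacked by nucleophiles and peroxides, and the butenolide has an acidic γ-hydrogen at C6. Both ester C–O bonds (C8, C13) are allylic to C7=C11, so the acyl groups must come last, and a free C8 hydroxyl can move the lactone from O6 to O8.

The opening lies in C6. It is at once the lactone carbinol carbon and allylic to the C4=C5 alkene that precedes the epoxide. Its C–O bond, alone among the C–O bonds, can therefore be ionised by zerovalent palladium and re-formed, and C6 need not be controlled while the skeleton is built.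

## Retrosynthesis

**Acyl groups (30 ⇒ 29 ⇒ 28 ⇒ 27).** The isovalerate and acetate C–O bonds are cut first, back to diol 28 and its bis-silyl ether 27. Esters at C8 and C13 are allylic and would be ionised by palladium, whereas silyl ethers are not, so the oxygens must travel as silyl ethers through the key step. The forward steps only need to distinguish a primary from a secondary hydroxyl.

**Epoxide (27 ⇒ 26).** The two C–O bonds of the oxirane are cut to the (E)-C4=C5 alkene of 26. The epoxide cannot come earlier, because this alkene is the allyl handle of the key step. It is the only electron-rich alkene left, so an electrophilic, reagent-controlled oxidant can find it and choose its face.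

**C6–O bond (26 ⇒ 25).** The lactone C6–O bond is cut and re-formed: 26 is taken back to its C6 epimer 25, obtained as a mixture with 26. This removes C6 from the list of centres that the skeleton-forming steps must control. The forward reaction must interconvert the epimers through an allylpalladium carboxylate and drain them into 26. Because simple ionisation and anti return only restores the starting epimer, the plan relies on the known face-exchange routes of allylpalladium carboxylates (syn return of the bound carboxylate, or displacement of palladium by palladium) and uses a catalyst loading that favours them.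

**Ring (25 ⇐ 24 ⇐ 21).** The ring is cut at C5–C6, together with the lactone, to the open-chain (Z)-formyl ester 21 with an (E)-alkenyl iodide at C5. An intramolecular Nozaki–Hiyama–Kishi reaction makes this bond, closes the ten-membered ring and delivers the C6 alkoxide next to the ester; its lack of C6 control is harmless here. Closing at C2–C3 by carbanion alkylation would expose the butenolide to strong base, and closing at C1=C10 by metathesis would have to form a trisubstituted ring alkene. The precursor 21 is acyclic with one stereocentre.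

**Formyl ester (21 ⇐ 20 ⇐ 17).** The tetrasubstituted Z alkene with an aldehyde and an ester cis to each other is traced to furan 17. Singlet oxygen turns a furan into exactly this unit, and a silyl group on the furan carbon that is to become C12 decides which α-carbon becomes the carboxyl. This avoids any stereoselective synthesis of a tetrasubstituted alkene.

**Side chain (17 ⇐ 14 ⇐ 10 + 13).** The C1=C10 bond is cut by cross-metathesis between α-methylene lactone 10 and diene 13. The (E)-alkylidene lactone 14 has C2 cis to C9, which is the ring-cis geometry of the target enal. The lactone also holds C14 at the acid level and masks O8 until reduction to diol 15. A Wittig or aldol construction of the same alkene would need more steps from 10.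

**C8 and the starting materials (10 ⇐ 6 + 7; 6 ⇐ 1; 13 ⇐ 11).** The C8–C9 bond is cut to furaldehyde 6 and bromomethylacrylate 7. A catalytic asymmetric 2-(alkoxycarbonyl)allylation sets C8 and gives the lactone in one step. Aldehyde 6 comes from furan-3-ylmethanol 1 by silyl migration and directed lithiation, and iodide 13 comes from hex-1-en-5-yne 11 by carboalumination. All three starting materials are commercial.

## Roads not taken

**Alternative 1:** The cut is C8–C9, made while the C1–C6 bond of a six-membered ring breaks. A potassium alkoxide (KH, 18-crown-6) flanked by two vicinal alkenyl groups undergoes an anionic oxy-Cope shift to the ten-membered C6 ketone A1, which carries a silyl group at C8 and an acetonide on C4/C5.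
- Merits: the ring comes from a sigmatropic expansion with a long record for cyclodecenones, and it needs no high dilution. C4 and C5 are fixed from the chiral pool before the ring exists. The C6 ketone allows C6 to be set by reduction.
- Weak points: the chair transition state gives the ring-trans C1=C10 alkene with C14 still a methyl group, so an allylic oxidation and an alkene inversion are owed. C11–C13 and both lactone bonds must still be built on a hindered ketone. The silyl-to-hydroxyl oxidation must spare two alkenes.
- Comparison: ring formation and the C4/C5 configuration are more secure there than in steps 13 and 16 here. The chosen plan offers in return that C11–C14 arrive at the right oxidation level before the ring closes and that an error at C6 is correctable.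

**Alternative 2:** The cuts are C7=C11 and O6–C12. A lithium ynolate carrying C13 adds to a C7 carbonyl group on the preformed ring, the oxetene opens to the tetrasubstituted alkene with the carboxylate beside C6, and desilylation of O6 closes the butenolide to give A2.
- Merits: all three lactone carbons and the alkene arrive in one operation. C6, C8 and the epoxide are set beforehand, so nothing rests on an equilibrium.
- Weak points: the carbonyl is flanked by oxygenated C6 and C8, so the torquoselective opening has two competing oxygen substituents. A fluoride that frees O6 can free O8, which closes the 12,8-olide equally well. The ynolate is a strong base facing two acidic α-hydrogens and an epoxide. The ten-membered ring still needs its own closure.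
- Comparison: A2 is better in step economy for the lactone and in having a kinetically defined C6. The chosen plan offers in return that C6–O is the only bond palladium can ionise while O8 is silylated, and that its basic steps never meet the epoxide.

**Alternative 3:** The cuts are C8–O and C13–O. Singlet oxygen (tetraphenylporphyrin C44H30N4, light) adds across the lactone-locked s-cis diene C8=C7–C11=C13 to give the 1,2-dioxine A3, and O–O reduction would give diol 28 directly.
- Merits: two C–O bonds and the C7=C11 alkene position come in one step, with no protecting groups on O8 and O13 and the shortest endgame.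
- Weak points: the C8 configuration depends on which face of the macrocycle the oxygen attacks, with no reagent to overrule it. The cross-conjugated dienyl lactone adds strain and Michael reactivity and must be made with C6 and the epoxide already correct. The peroxide has a hydrogen at C8 and is prone to Kornblum–DeLaMare isomerisation. The reduction must spare epoxide and enal.
- Comparison: A3 is better in step count and protecting-group economy. The chosen plan offers in return a catalyst-set C8, a correctable C6 and close precedent for each step.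

Key step: step 15

## Route

Remark on names: germacrane locants are used throughout (C12 lactone carbonyl, C13 the CH2O carbon on C11, C14 on C10, C15 the methyl on C4). TBS = tert-butyldimethylsilyl, TES = triethylsilyl, Fur = 5-TBS-4-(TBS-oxymethyl)furan-3-yl.

Assumption: the (6S) epimer 26, with the C6–O and C8–O bonds on opposite ring faces, is taken to be the more stable C6 epimer of the bis-silyl lactone.

Step 1
Reactants: 1 furan-3-ylmethanol
Product: 2 tert-butyl(furan-3-ylmethoxy)dimethylsilane
Conditions: TBSCl, imidazole, DMF, rt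
Reagents that add atoms: tert-butyl(chloro)dimethylsilane, CC(C)(C)[Si](C)(C)Cl
Why: Standard silylation of a primary alcohol; this silyl group is the one that later moves to the furan carbon and directs the furan oxidation.

Step 2
Reactants: 2 tert-butyl(furan-3-ylmethoxy)dimethylsilane
Product: 3 [2-(tert-butyldimethylsilyl)furan-3-yl]methanol
Conditions: n-BuLi, HMPA, THF, −78 °C → rt; H2O
Reagents that add atoms: none
Why: Retro-[1,4]-Brook rearrangement: lithiation at the furan α-position next to the side chain is followed by O→C silyl migration, a known entry to 2-silyl-3-(hydroxymethyl)furans.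

Step 3
Reactants: 3 [2-(tert-butyldimethylsilyl)furan-3-yl]methanol
Product: 5 5-(tert-butyldimethylsilyl)-4-(hydroxymethyl)furan-3-carbaldehyde, via dilithio furan 4 (not isolated)
Conditions: n-BuLi (2.2 equiv), DME, 0 °C; DMF, −78 °C → rt; H2O
Reagents that add atoms: N,N-dimethylformamide, CN(C)C=O
Why: Alkoxide-directed ortho-lithiation: with C2 blocked by silicon the lithium alkoxide steers metalation to C4 and not to the free α-position, and formylation gives the 3,4-disubstituted pattern.

Step 4
Reactants: 5 5-(tert-butyldimethylsilyl)-4-(hydroxymethyl)furan-3-carbaldehyde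
Product: 6 5-(tert-butyldimethylsilyl)-4-[(tert-butyldimethylsilyloxy)methyl]furan-3-carbaldehyde
Conditions: TBSCl, imidazole, DMF, rt
Reagents that add atoms: tert-butyl(chloro)dimethylsilane, CC(C)(C)[Si](C)(C)Cl
Why: Standard silylation; it installs the C13 silyl ether that is kept until step 17.

Step 5
Reactants: 6 5-(tert-butyldimethylsilyl)-4-[(tert-butyldimethylsilyloxy)methyl]furan-3-carbaldehyde; 7 ethyl 2-(bromomethyl)prop-2-enoate
Product: 10 (5S)-5-Fur-3-methylideneoxolan-2-one, via trimethylsilyl ether 8 (not isolated), via hydroxy ester 9 (not isolated)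
Conditions: CrCl2 (10 mol %), chiral 1,8-bis(oxazolinyl)carbazole ligand (12 mol %), Mn, TMSCl, THF, rt; then PPTS, MeOH, 0 °C; CSA (cat.), toluene, rt
Reagents that add atoms: none
Why: Catalytic asymmetric Nozaki–Hiyama allylation with a 2-(alkoxycarbonyl)allyl bromide, a known route to γ-aryl α-methylene-γ-butyrolactones; the ligand enantiomer is chosen so that the allylchromium adds to the Si face of the aldehyde, which gives (S) at C8, and mild acid then removes the trimethylsilyl group and closes the lactone.

Step 6
Reactants: 11 hex-1-en-5-yne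
Product: 13 (1E)-1-iodo-2-methylhexa-1,5-diene, via alkenylalane 12 (not isolated)
Conditions: AlMe3, Cp2ZrCl2 (25 mol %), CH2Cl2, 0 °C → rt; then I2, THF, −30 °C
Reagents that add atoms: trimethylaluminium, C[Al](C)C; iodine, II
Why: Zirconium-catalysed carboalumination (Negishi) adds methyl and aluminium syn across the terminal alkyne only, and iodinolysis with retention gives the (E)-iodide that carries C1–C5 and C15.

Step 7
Reactants: 10 (5S)-5-Fur-3-methylideneoxolan-2-one; 13 (1E)-1-iodo-2-methylhexa-1,5-diene
Product: 14 (3E,5S)-5-Fur-3-[(4E)-5-iodo-4-methylpent-4-en-1-ylidene]oxolan-2-one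
Conditions: second-generation Hoveyda–Grubbs catalyst C31H38Cl2N2ORu (10 mol %), 2,6-dichloro-1,4-benzoquinone (20 mol %), 13 (3 equiv), CH2Cl2, 40 °C
Reagents that add atoms: none
Why: Cross-metathesis of α-methylene-γ-butyrolactones with terminal alkenes is known to give (E)-α-alkylidene lactones, the quinone suppressing migration of the alkene into the ring; the E geometry (C2 cis to C9) is the ring-cis C1=C10 geometry of the target, and the trisubstituted alkenyl iodide does not take part.

Step 8
Reactants: 14 (3E,5S)-5-Fur-3-[(4E)-5-iodo-4-methylpent-4-en-1-ylidene]oxolan-2-one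
Product: 15 (2E,4S)-4-Fur-2-[(4E)-5-iodo-4-methylpent-4-en-1-ylidene]butane-1,4-diol
Conditions: i-Bu2AlH (4 equiv), CH2Cl2, −78 → 0 °C; aq. KNaC4H4O6
Reagents that add atoms: none
Why: 1,2-Reduction of the conjugated lactone to the allylic 1,4-diol frees C14–OH and C8–OH with the alkene geometry kept; the alkenyl iodide and the silyl groups are inert to the hydride.

Step 9
Reactants: 15 (2E,4S)-4-Fur-2-[(4E)-5-iodo-4-methylpent-4-en-1-ylidene]butane-1,4-diol
Product: 16 (1S,3E,7E)-1-Fur-8-iodo-7-methyl-3-[(triethylsilyloxy)methyl]octa-3,7-dien-1-ol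
Conditions: TESCl (1.05 equiv), imidazole, CH2Cl2, −40 °C
Reagents that add atoms: chlorotriethylsilane, CC[Si](CC)(CC)Cl
Why: The primary allylic hydroxyl is silylated ahead of the hindered secondary C8 hydroxyl; TES is chosen because it can later be removed beside both TBS ethers.

Step 10
Reactants: 16 (1S,3E,7E)-1-Fur-8-iodo-7-methyl-3-[(triethylsilyloxy)methyl]octa-3,7-dien-1-ol
Product: 17 the C8 (carbinol) TBS ether of 16
Conditions: TBSOTf, 2,6-lutidine, CH2Cl2, −78 °C
Reagents that add atoms: tert-butyldimethylsilyl trifluoromethanesulfonate, CC(C)(C)[Si](C)(C)OS(=O)(=O)C(F)(F)F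
Why: Silyl triflate silylation of a hindered secondary alcohol; C8 now carries the ether that survives the palladium step.

Step 11
Reactants: 17 the C8 TBS ether of 16
Product: 20 (5RS)-5-hydroxy-4-[(1S,3E,7E)-1-(TBS-oxy)-8-iodo-7-methyl-3-(TES-oxymethyl)octa-3,7-dien-1-yl]-3-(TBS-oxymethyl)furan-2(5H)-one, via endoperoxide 18 (not isolated), via silyl ester 19 (not isolated)
Conditions: O2, visible light, tetraphenylporphyrin C44H30N4 (cat.), CH2Cl2, −78 °C; then H2O, THF, rt
Reagents that add atoms: dioxygen, O=O
Why: Singlet oxygen adds [4+2] to the furan and the silyl group shifts from carbon to peroxide oxygen, so the silicon-bearing carbon becomes the carboxyl carbon C12 and the unsubstituted α-carbon becomes C6 at the aldehyde level; hydrolysis gives the γ-hydroxybutenolide, and at −78 °C the furan reacts far faster than the trisubstituted alkenes undergo the ene reaction.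

Step 12
Reactants: 20 the γ-hydroxybutenolide
Product: 21 methyl (2Z,4S,6E,10E)-4-(TBS-oxy)-2-(TBS-oxymethyl)-3-formyl-11-iodo-10-methyl-6-(TES-oxymethyl)undeca-2,6,10-trienoate
Conditions: MeI, K2CO3, DMF, 0 °C → rt
Reagents that add atoms: iodomethane, CI
Why: The pseudo-acid ionises to the open (Z)-formyl carboxylate, which is alkylated on oxygen to the normal methyl ester (the ring–chain behaviour by which 3-hydroxyphthalide gives methyl 2-formylbenzoate); this exposes the C6 aldehyde cis to the C12 ester.

Step 13
Reactants: 21 the methyl (Z)-formyl ester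
Product: 24 (6RS,8S)-8,13-bis(TBS-oxy)-14-hydroxygermacra-1(10)E,4E,7(11)-trien-12,6-olide, via hydroxy ester 22 (not isolated), via triethylsilyl lactone 23 (not isolated)
Conditions: CrCl2 (6 equiv), NiCl2 (2 mol %), DMSO–THF, rt, slow addition to 2 mM; H2O; then PPTS, MeOH–CH2Cl2, 0 °C → rt
Reagents that add atoms: none
Why: Intramolecular Nozaki–Hiyama–Kishi reaction: the alkenylchromium from the C5 iodide adds to the C6 aldehyde with retention of the E alkene and closes the ten-membered ring, the C6 alkoxide lactonises onto the cis ester, and acidic methanol then removes only the TES ether; no selectivity at C6 is sought because both epimers feed step 15.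

Step 14
Reactants: 24 the C14 alcohol (both C6 epimers)
Product: 25 (6R,8S)-8,13-bis(TBS-oxy)-14-oxogermacra-1(10)E,4E,7(11)-trien-12,6-olide, the 6-epi lactone, carried on unseparated from its (6S) epimer
Conditions: MnO2, CH2Cl2, rt
Reagents that add atoms: none
Why: Selective oxidation of the only free allylic alcohol to the enal; the ring-cis (CIP E) geometry is the stable one for a 2-alkyl-2-enal and is kept.

Step 15
Reactants: 25 the 6-epi lactone (6R), as the unseparated mixture of C6 epimers from step 14
Product: 26 (6S,8S)-8,13-bis(TBS-oxy)-14-oxogermacra-1(10)E,4E,7(11)-trien-12,6-olide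
Conditions: Pd(PPh3)4 (10 mol %), THF (degassed), 45 °C
Reagents that add atoms: none
Why: Zerovalent palladium ionises the allylic C6–O bond of either epimer, anti to the leaving carboxylate, to an η3-allyl complex over C4–C5–C6 with the (Z)-butenoate as tethered counter-ion; the closest known reaction type is the palladium-catalysed ionisation–return (Tsuji–Trost manifold) that epimerises allylic esters and equilibrates vinyl lactones. The carboxylate returns to C6 by a 5-exo closure that re-forms the butenolide: return anti to palladium restores the starting epimer, whereas return of the palladium-bound carboxylate on the same face, or return after displacement of palladium by a second zerovalent palladium, gives the other, so the two lactones interconvert without a σ-complex at C4. C6 is the only new stereocentre and is set under thermodynamic control by the fixed C8 centre, relayed through planar C7 and the ring, the sink being taken as 26. Closure at C6 and not at C4 is secured by ring size (five- against seven-membered) and by the hindered tertiary C4 terminus, and any seven-membered lactone is itself an allylic ester that is re-ionised. The E geometry of C4=C5 holds as long as the syn,syn allyl is kept, which the reluctance of palladium to σ-bond at tertiary C4 supports. The silyl ethers at C8 and C13 are allylic but are not leaving groups, and the absence of base keeps β-hydride elimination to dienes slow. The 10 mol % loading is chosen because face exchange by palladium displacement is second order in palladium.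

Step 16
Reactants: 26 the (6S) lactone
Product: 27 (4R,5R,6R,8S)-8,13-bis(TBS-oxy)-4,5-epoxy-14-oxogermacra-1(10)E,7(11)-dien-12,6-olide
Conditions: D-fructose-derived ketone C12H18O6 (30 mol %), KHSO5 (as 2KHSO5·KHSO4·K2SO4), K2CO3, n-Bu4NHSO4, MeCN–CH2(OMe)2–aq. Na2B4O7 buffer (pH 10.5), 0 °C
Reagents that add atoms: potassium peroxymonosulfate, [K+].[O-]S(=O)(=O)OO
Why: Shi epoxidation: the chiral dioxirane attacks the only electron-rich alkene, and for an (E)-trisubstituted alkene the spiro transition state of the D-fructose-derived ketone gives the (R,R)-oxirane, here (4R,5R); the enal and butenolide alkenes are too electron-poor to react. (C6 keeps its geometry; its descriptor changes to R because C5 now outranks C7.)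

Step 17
Reactants: 27 the bis-silyl epoxide
Product: 28 (4R,5R,6R,8S)-4,5-epoxy-8,13-dihydroxy-14-oxogermacra-1(10)E,7(11)-dien-12,6-olide
Conditions: HF·pyridine, pyridine, THF, 0 °C → rt
Reagents that add atoms: none
Why: Pyridine-buffered fluoride cleaves both TBS ethers; the electron-poor C1=C10 enal cannot take part in transannular opening of the epoxide, and the near-neutral medium limits lactone migration to O8.

Step 18
Reactants: 28 the 8,13-diol
Product: 29 (4R,5R,6R,8S)-13-acetoxy-4,5-epoxy-8-hydroxy-14-oxogermacra-1(10)E,7(11)-dien-12,6-olide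
Conditions: AcCl (1.05 equiv), 2,4,6-collidine, CH2Cl2, −78 °C
Reagents that add atoms: acetyl chloride, CC(=O)Cl
Why: Acyl chloride with a hindered pyridine base at low temperature acetylates primary alcohols selectively over secondary ones.

Step 19
Reactants: 29 the 13-acetate
Product: 30 (4R,5R,6R,8S)-13-acetoxy-4,5-epoxy-8-(3-methylbutanoyloxy)-14-oxogermacra-1(10)E,7(11)-dien-12,6-olide (CNP0289605.1)
Conditions: 3-methylbutanoic anhydride, DMAP (cat.), pyridine, CH2Cl2, 0 °C
Reagents that add atoms: 3-methylbutanoic anhydride, CC(C)CC(=O)OC(=O)CC(C)C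
Why: DMAP-catalysed acylation of the secondary allylic alcohol with retention at C8; fast acylation under weakly basic conditions outruns lactone migration.

## Compound list

1 | furan-3-ylmethanol | OCc1ccoc1 | starting material
2 | tert-butyl(furan-3-ylmethoxy)dimethylsilane | CC(C)(C)[Si](C)(C)OCc1ccoc1 | intermediate
3 | [2-(tert-butyldimethylsilyl)furan-3-yl]methanol | OCc1ccoc1[Si](C)(C)C(C)(C)C | intermediate
4 | lithium [2-(tert-butyldimethylsilyl)-4-lithiofuran-3-yl]methanolate | [Li]OCc1c([Li])coc1[Si](C)(C)C(C)(C)C | intermediate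
5 | 5-(tert-butyldimethylsilyl)-4-(hydroxymethyl)furan-3-carbaldehyde | OCc1c(C=O)coc1[Si](C)(C)C(C)(C)C | intermediate
6 | 5-(tert-butyldimethylsilyl)-4-[(tert-butyldimethylsilyloxy)methyl]furan-3-carbaldehyde | CC(C)(C)[Si](C)(C)OCc1c(C=O)coc1[Si](C)(C)C(C)(C)C | intermediate
7 | ethyl 2-(bromomethyl)prop-2-enoate | CCOC(=O)C(=C)CBr | starting material
8 | ethyl (4S)-4-Fur-2-methylidene-4-(trimethylsilyloxy)butanoate | CC(C)(C)[Si](C)(C)OCc1c([C@@H](O[Si](C)(C)C)CC(=C)C(=O)OCC)coc1[Si](C)(C)C(C)(C)C | intermediate
9 | ethyl (4S)-4-Fur-4-hydroxy-2-methylidenebutanoate | CC(C)(C)[Si](C)(C)OCc1c([C@@H](O)CC(=C)C(=O)OCC)coc1[Si](C)(C)C(C)(C)C | intermediate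
10 | (5S)-5-Fur-3-methylideneoxolan-2-one | CC(C)(C)[Si](C)(C)OCc1c([C@@H]2CC(=C)C(=O)O2)coc1[Si](C)(C)C(C)(C)C | intermediate
11 | hex-1-en-5-yne | C=CCCC#C | starting material
12 | dimethyl[(1E)-2-methylhexa-1,5-dien-1-yl]alane | C=CCC/C(C)=C/[Al](C)C | intermediate
13 | (1E)-1-iodo-2-methylhexa-1,5-diene | C=CCC/C(C)=C/I | intermediate
14 | (3E,5S)-5-Fur-3-[(4E)-5-iodo-4-methylpent-4-en-1-ylidene]oxolan-2-one | CC(C)(C)[Si](C)(C)OCc1c([C@@H]2C/C(=C\CC/C(C)=C/I)C(=O)O2)coc1[Si](C)(C)C(C)(C)C | intermediate
15 | (2E,4S)-4-Fur-2-[(4E)-5-iodo-4-methylpent-4-en-1-ylidene]butane-1,4-diol | CC(C)(C)[Si](C)(C)OCc1c([C@@H](O)C/C(CO)=C\CC/C(C)=C/I)coc1[Si](C)(C)C(C)(C)C | intermediate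
16 | (1S,3E,7E)-1-Fur-8-iodo-7-methyl-3-[(triethylsilyloxy)methyl]octa-3,7-dien-1-ol | CC(C)(C)[Si](C)(C)OCc1c([C@@H](O)C/C(CO[Si](CC)(CC)CC)=C\CC/C(C)=C/I)coc1[Si](C)(C)C(C)(C)C | intermediate
17 | C8 TBS ether of 16 | CC(C)(C)[Si](C)(C)OCc1c([C@@H](O[Si](C)(C)C(C)(C)C)C/C(CO[Si](CC)(CC)CC)=C\CC/C(C)=C/I)coc1[Si](C)(C)C(C)(C)C | intermediate
18 | 2,5-endoperoxide of furan 17 (peroxide bridge between the silyl-bearing carbon and the free α-carbon) | CC(C)(C)[Si](C)(C)OCC1=C([C@@H](O[Si](C)(C)C(C)(C)C)C/C(CO[Si](CC)(CC)CC)=C\CC/C(C)=C/I)C2OOC1([Si](C)(C)C(C)(C)C)O2 | intermediate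
19 | TBS ester corresponding to methyl ester 21 | CC(C)(C)[Si](C)(C)OC(=O)/C(CO[Si](C)(C)C(C)(C)C)=C(\C=O)[C@@H](O[Si](C)(C)C(C)(C)C)C/C(CO[Si](CC)(CC)CC)=C\CC/C(C)=C/I | intermediate
20 | (5RS)-5-hydroxy-4-[(1S,3E,7E)-1-(TBS-oxy)-8-iodo-7-methyl-3-(TES-oxymethyl)octa-3,7-dien-1-yl]-3-(TBS-oxymethyl)furan-2(5H)-one | CC(C)(C)[Si](C)(C)OCC1=C([C@@H](O[Si](C)(C)C(C)(C)C)C/C(CO[Si](CC)(CC)CC)=C\CC/C(C)=C/I)C(O)OC1=O | intermediate
21 | methyl (2Z,4S,6E,10E)-4-(TBS-oxy)-2-(TBS-oxymethyl)-3-formyl-11-iodo-10-methyl-6-(TES-oxymethyl)undeca-2,6,10-trienoate | COC(=O)/C(CO[Si](C)(C)C(C)(C)C)=C(\C=O)[C@@H](O[Si](C)(C)C(C)(C)C)C/C(CO[Si](CC)(CC)CC)=C\CC/C(C)=C/I | intermediate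
22 | methyl (6RS,8S)-8,13-bis(TBS-oxy)-6-hydroxy-14-(TES-oxy)germacra-1(10)E,4E,7(11)E-trien-12-oate | COC(=O)/C(CO[Si](C)(C)C(C)(C)C)=C1/[C@@H](O[Si](C)(C)C(C)(C)C)C/C(CO[Si](CC)(CC)CC)=C\CC/C(C)=C/C1O | intermediate
23 | (6RS,8S)-8,13-bis(TBS-oxy)-14-(TES-oxy)germacra-1(10)E,4E,7(11)-trien-12,6-olide | CC(C)(C)[Si](C)(C)OCC1=C2[C@@H](O[Si](C)(C)C(C)(C)C)C/C(CO[Si](CC)(CC)CC)=C\CC/C(C)=C/C2OC1=O | intermediate
24 | (6RS,8S)-8,13-bis(TBS-oxy)-14-hydroxygermacra-1(10)E,4E,7(11)-trien-12,6-olide | CC(C)(C)[Si](C)(C)OCC1=C2[C@@H](O[Si](C)(C)C(C)(C)C)C/C(CO)=C\CC/C(C)=C/C2OC1=O | intermediate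
25 | (6R,8S)-8,13-bis(TBS-oxy)-14-oxogermacra-1(10)E,4E,7(11)-trien-12,6-olide (6-epi lactone, handled as the mixture with 26) | CC(C)(C)[Si](C)(C)OCC1=C2[C@@H](O[Si](C)(C)C(C)(C)C)C/C(C=O)=C\CC/C(C)=C/[C@H]2OC1=O | intermediate
26 | (6S,8S)-8,13-bis(TBS-oxy)-14-oxogermacra-1(10)E,4E,7(11)-trien-12,6-olide | CC(C)(C)[Si](C)(C)OCC1=C2[C@@H](O[Si](C)(C)C(C)(C)C)C/C(C=O)=C\CC/C(C)=C/[C@@H]2OC1=O | intermediate
27 | (4R,5R,6R,8S)-8,13-bis(TBS-oxy)-4,5-epoxy-14-oxogermacra-1(10)E,7(11)-dien-12,6-olide | CC(C)(C)[Si](C)(C)OCC1=C2[C@@H](O[Si](C)(C)C(C)(C)C)C/C(C=O)=C\CC[C@@]3(C)O[C@@H]3[C@@H]2OC1=O | intermediate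
28 | (4R,5R,6R,8S)-4,5-epoxy-8,13-dihydroxy-14-oxogermacra-1(10)E,7(11)-dien-12,6-olide | OCC1=C2[C@@H](O)C/C(C=O)=C\CC[C@@]3(C)O[C@@H]3[C@@H]2OC1=O | intermediate
29 | (4R,5R,6R,8S)-13-acetoxy-4,5-epoxy-8-hydroxy-14-oxogermacra-1(10)E,7(11)-dien-12,6-olide | CC(=O)OCC1=C2[C@@H](O)C/C(C=O)=C\CC[C@@]3(C)O[C@@H]3[C@@H]2OC1=O | intermediate
30 | (4R,5R,6R,8S)-13-acetoxy-4,5-epoxy-8-(3-methylbutanoyloxy)-14-oxogermacra-1(10)E,7(11)-dien-12,6-olide (CNP0289605.1) | CC(=O)OCC1=C2[C@@H](OC(=O)CC(C)C)C/C(C=O)=C\CC[C@@]3(C)O[C@@H]3[C@@H]2OC1=O | target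

## Step count and least certain steps

Total: 19 steps. Longest linear sequence: 18 steps (1 → 30 through steps 1–5 and 7–19); step 6 is a one-step branch.

**Step 15 (key step).** The equilibrium may not lie far enough on the side of 26. Face exchange may also be slower than β-hydride elimination from the allyl complex, or σ-bonding at C4 may leak the E alkene to Z. These would be seen as incomplete convergence, loss of material to dienyl acids, or a ring-cis C4=C5 lactone.

Fallback: control C6 when the C5–C6 bond is made. Setting out from 21, the Nozaki–Hiyama–Kishi closure is run with CrCl2 pre-complexed to a chiral oxazoline–sulfonamide ligand (NiCl2 co-catalyst, amine base), a known way to bias the aldehyde face in alkenylchromium additions. The same acidic methanol work-up then gives the single epimer (6S,8S)-8,13-bis(TBS-oxy)-14-hydroxygermacra-1(10)E,4E,7(11)-trien-12,6-olide F1, through the (6S) members of 22 and 23. MnO2 oxidation of F1 returns to the route at 26.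

**Step 13.** Closure of the strained ten-membered ring may be slower than protodeiodination or intermolecular coupling, and divalent chromium may transfer an electron to the formyl-enoate before the alkenylchromium adds.

Fallback: make the C5–C6 bond between two molecules and close the ring at C1=C10 by metathesis, setting out from 10 and returning at 23.
- Lactone 10 is reduced with i-Bu2AlH to (4S)-4-Fur-2-methylidenebutane-1,4-diol F2.
- TESCl gives (1S)-1-Fur-3-[(triethylsilyloxy)methyl]but-3-en-1-ol F3, and TBSOTf gives its C1 TBS ether F4.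
- Singlet oxygen and water give (5RS)-5-hydroxy-4-[(1S)-1-(TBS-oxy)-3-(TES-oxymethyl)but-3-en-1-yl]-3-(TBS-oxymethyl)furan-2(5H)-one F5.
- MeI/K2CO3 gives methyl (2Z,4S)-4-(TBS-oxy)-2-(TBS-oxymethyl)-3-formyl-6-(TES-oxymethyl)hepta-2,6-dienoate F6.
- Intermolecular Nozaki–Hiyama–Kishi coupling of F6 with an excess of iodide 13 (catalytic CrCl2, Mn, TMSCl, so that the aldehyde meets little divalent chromium), with lactonisation on work-up, gives (5RS)-5-[(1E)-2-methylhexa-1,5-dien-1-yl]-4-[(1S)-1-(TBS-oxy)-3-(TES-oxymethyl)but-3-en-1-yl]-3-(TBS-oxymethyl)furan-2(5H)-one F7.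
- Ring-closing metathesis of F7 (second-generation Grubbs catalyst C46H65Cl2N2PRu, toluene, 80 °C, high dilution) joins C1 to C10 in the ring-cis sense and gives 23.

**Step 16.** The aldehyde may be over-oxidised by peroxymonosulfate at pH 10.5. The face preferred by the chiral dioxirane may also be the one the ring conformation hides, giving slow reaction or poor facial selectivity.

Fallback: a peroxide-free two-step route that puts the oxygen on the face opposite to electrophilic attack, setting out from 26 and returning at 27. NBS in aqueous THF forms the bromonium ion on the exposed face and water opens it at tertiary C4, giving (4R,5S,6R,8S)-5-bromo-8,13-bis(TBS-oxy)-4-hydroxy-14-oxogermacra-1(10)E,7(11)-dien-12,6-olide F8. K2CO3 in MeCN closes the oxirane with inversion at C5 to give 27.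

**Step 17.** Once the C8 hydroxyl is free the lactone may migrate from O6 to O8, and the acidic fluoride source may open the trisubstituted epoxide.

Fallback: unmask and acylate the two oxygens one at a time so that the diol is never formed, setting out from 27 and returning at 29.
- Brief treatment with HF·pyridine/pyridine at 0 °C removes the primary silyl ether first, giving (4R,5R,6R,8S)-8-(TBS-oxy)-4,5-epoxy-13-hydroxy-14-oxogermacra-1(10)E,7(11)-dien-12,6-olide F9.
- Acetylation (Ac2O, pyridine) gives (4R,5R,6R,8S)-13-acetoxy-8-(TBS-oxy)-4,5-epoxy-14-oxogermacra-1(10)E,7(11)-dien-12,6-olide F10.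
- Removal of the remaining silyl ether gives 29, which is acylated at once as in step 19.

## Further compounds

F1 | step 15 | (6S,8S)-8,13-bis(TBS-oxy)-14-hydroxygermacra-1(10)E,4E,7(11)-trien-12,6-olide | CC(C)(C)[Si](C)(C)OCC1=C2[C@@H](O[Si](C)(C)C(C)(C)C)C/C(CO)=C\CC/C(C)=C/[C@@H]2OC1=O
F2 | step 13 | (4S)-4-Fur-2-methylidenebutane-1,4-diol | CC(C)(C)[Si](C)(C)OCc1c([C@@H](O)CC(=C)CO)coc1[Si](C)(C)C(C)(C)C
F3 | step 13 | (1S)-1-Fur-3-[(triethylsilyloxy)methyl]but-3-en-1-ol | CC(C)(C)[Si](C)(C)OCc1c([C@@H](O)CC(=C)CO[Si](CC)(CC)CC)coc1[Si](C)(C)C(C)(C)C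
F4 | step 13 | C1 TBS ether of F3 | CC(C)(C)[Si](C)(C)OCc1c([C@@H](O[Si](C)(C)C(C)(C)C)CC(=C)CO[Si](CC)(CC)CC)coc1[Si](C)(C)C(C)(C)C
F5 | step 13 | (5RS)-5-hydroxy-4-[(1S)-1-(TBS-oxy)-3-(TES-oxymethyl)but-3-en-1-yl]-3-(TBS-oxymethyl)furan-2(5H)-one | CC(C)(C)[Si](C)(C)OCC1=C([C@@H](O[Si](C)(C)C(C)(C)C)CC(=C)CO[Si](CC)(CC)CC)C(O)OC1=O
F6 | step 13 | methyl (2Z,4S)-4-(TBS-oxy)-2-(TBS-oxymethyl)-3-formyl-6-(TES-oxymethyl)hepta-2,6-dienoate | COC(=O)/C(CO[Si](C)(C)C(C)(C)C)=C(\C=O)[C@@H](O[Si](C)(C)C(C)(C)C)CC(=C)CO[Si](CC)(CC)CC
F7 | step 13 | (5RS)-5-[(1E)-2-methylhexa-1,5-dien-1-yl]-4-[(1S)-1-(TBS-oxy)-3-(TES-oxymethyl)but-3-en-1-yl]-3-(TBS-oxymethyl)furan-2(5H)-one | CC(C)(C)[Si](C)(C)OCC1=C([C@@H](O[Si](C)(C)C(C)(C)C)CC(=C)CO[Si](CC)(CC)CC)C(/C=C(\C)CCC=C)OC1=O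
F8 | step 16 | (4R,5S,6R,8S)-5-bromo-8,13-bis(TBS-oxy)-4-hydroxy-14-oxogermacra-1(10)E,7(11)-dien-12,6-olide | CC(C)(C)[Si](C)(C)OCC1=C2[C@@H](O[Si](C)(C)C(C)(C)C)C/C(C=O)=C\CC[C@@](C)(O)[C@@H](Br)[C@@H]2OC1=O
F9 | step 17 | (4R,5R,6R,8S)-8-(TBS-oxy)-4,5-epoxy-13-hydroxy-14-oxogermacra-1(10)E,7(11)-dien-12,6-olide | OCC1=C2[C@@H](O[Si](C)(C)C(C)(C)C)C/C(C=O)=C\CC[C@@]3(C)O[C@@H]3[C@@H]2OC1=O
F10 | step 17 | (4R,5R,6R,8S)-13-acetoxy-8-(TBS-oxy)-4,5-epoxy-14-oxogermacra-1(10)E,7(11)-dien-12,6-olide | CC(=O)OCC1=C2[C@@H](O[Si](C)(C)C(C)(C)C)C/C(C=O)=C\CC[C@@]3(C)O[C@@H]3[C@@H]2OC1=O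
A1 | alternative 1 | ten-membered C6 ketone with 8-dimethyl(phenyl)silyl group, 4,5-O-isopropylidene and ring-trans C1=C10 alkene | O=C1C[C@@H]([Si](C)(C)c3ccccc3)C/C(C)=C/CC[C@@]2(C)OC(C)(C)O[C@@H]12
A2 | alternative 2 | 4,5-epoxy-8,13-dihydroxy butenolide with C14 4-methoxybenzyl ether | OCC1=C2[C@@H](O)C/C(COCc3ccc(OC)cc3)=C\CC[C@@]4(C)O[C@@H]4[C@@H]2OC1=O
A3 | alternative 3 | C8/C13 endoperoxide (1,2-dioxine) fused to the butenolide | C1OO[C@H]2C/C(C=O)=C\CC[C@@]3(C)O[C@@H]3[C@@H]4OC(=O)C1=C24
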